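**Strategy.** The key step exploits the fact that the carbocycle (C1 ketone, C2 benzoylated, C3 enol, C4 prenylated, C5 ketone, C6 quaternary) is a cyclised triketide whose C3–C4–C5 segment is a prenylmalonyl unit. This unit, as (chlorocarbonyl)prenylketene, is inserted in one flask between two enolates: a fully substituted butanolide enolate gives C5–C6 and acetophenone enolate gives C2–C3. The precursor is a 3-geranylbutanolide that disguises C1 and the C6 prenyl group; its carbinol stereocentre directs the acylation of C6, so no reagent has to tell prenyl from geranyl. Claisen closure C2–C1 then opens the lactone and a Horner–Wittig elimination releases the prenyl group.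

Key step: step 8

Remark: kolanone is a tautomeric β-triketone; 19 is written as the enol tautomer of the target structure, in which the quaternary carbon C6 is R.

**Step 1**
Reactants: 1 diethyl malonate; 2 1-bromo-3-methylbut-2-ene (prenyl bromide)
Product: 3 diethyl 2-(3-methylbut-2-en-1-yl)malonate
Conditions: NaOEt, EtOH, 0 °C to rt (1 in excess)
Reagents that add atoms: none
Why: Malonic ester alkylation (SN2 of the sodium enolate on the primary allylic bromide), in which the excess of 1 should suppress dialkylation.

**Step 2**
Reactants: 3
Product: 4 2-(3-methylbut-2-en-1-yl)malonic acid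
Conditions: KOH, EtOH/H2O, rt; then cold dilute HCl, extraction below rt
Reagents that add atoms: potassium hydroxide, [K+].[OH-]
Why: Saponification of both esters, with cold acidification to avoid decarboxylation of the malonic acid and hydration of the alkene.

**Step 3**
Reactants: 4
Product: 6 (chlorocarbonyl)(3-methylbut-2-en-1-yl)ketene, via malonyl dichloride 5 (not isolated)
Conditions: (COCl)2, N,N-dimethylformamide (cat.), CH2Cl2, 0 °C to rt, N2 sweep; then bulb-to-bulb distillation under reduced pressure
Reagents that add atoms: oxalyl chloride, O=C(Cl)C(Cl)=O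
Why: Acid chloride formation followed by thermal loss of HCl from the monosubstituted malonyl dichloride, the standard entry to (chlorocarbonyl)ketenes, should give a bis-electrophile that has no acidic C–H.

**Step 4**
Reactants: 7 isopropyldiphenylphosphine
Product: 8 isopropyldiphenylphosphine oxide
Conditions: H2O2 (30 % aq.), acetone, 0 °C to rt
Reagents that add atoms: hydrogen peroxide, OO
Why: Oxidation of the tertiary phosphine to its oxide.

**Step 5**
Reactants: 8; 9 methyl 4-chloro-4-oxobutanoate
Product: 10 methyl 5-(diphenylphosphoryl)-5-methyl-4-oxohexanoate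
Conditions: n-BuLi, THF, −78 °C; then transfer of the anion into 9 (excess) in THF, −78 °C
Reagents that add atoms: none
Why: The α-lithiated phosphine oxide is C-acylated by the acid chloride, which is far more electrophilic than the methyl ester, and inverse addition keeps the enolisable ketone product away from excess carbanion (acylation half of the Horner–Wittig acylation–reduction sequence).

**Step 6**
Reactants: 10
Product: 12 (5S)-5-[2-(diphenylphosphoryl)propan-2-yl]oxolan-2-one, via hydroxy ester 11 (not isolated)
Conditions: (R)-tetrahydro-1-methyl-3,3-diphenyl-1H,3H-pyrrolo[1,2-c][1,3,2]oxazaborole (cat.), BH3·SMe2, THF, −20 °C; MeOH; then p-toluenesulfonic acid (cat.), toluene, 50 °C; recrystallisation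
Reagents that add atoms: none
Why: Corey–Bakshi–Shibata reduction in which the quaternary phosphoryl-bearing carbon is the large ketone substituent, so that the (R)-oxazaborolidine should give the S carbinol (the sense known for tert-alkyl ketones), followed by acid-catalysed lactonisation; this carbinol is the only stereocentre set by a chiral reagent and later controls C6.

**Step 7**
Reactants: 12; 13 geranyl bromide
Product: 14 (3R,5S)-3-[(2E)-3,7-dimethylocta-2,6-dien-1-yl]-5-[2-(diphenylphosphoryl)propan-2-yl]oxolan-2-one
Conditions: LiN(i-Pr)2, THF, −78 °C; then 13, −78 to −40 °C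
Reagents that add atoms: none
Why: Alkylation of the butanolide lithium enolate by the allylic bromide, expected trans to the bulky 5-substituent; the configuration at lactone C3 is of no consequence because this carbon is enolised again in step 8.

**Step 8**
Reactants: 14; 6; 15 acetophenone
Product: 19 kolanone, via acylketene 16 (not isolated), via triketide lactone 17 (not isolated), via hydroxyphosphine oxide 18 (not isolated)
Conditions: 14, LiN(i-Pr)2, THF, −78 °C; enolate added to 6 (slight excess) in THF, −78 °C; then lithium enolate of 15 [15, LiN(SiMe3)2, THF; excess], −78 °C to rt; then KOt-Bu, N,N-dimethylformamide, rt to 50 °C; cold dilute HCl work-up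
Reagents that add atoms: none
Why: The lithium enolate of 14 is C-acylated by 6 (attack at either electrophilic carbon leads, after loss of chloride, to the same acylketene 16, which has no acidic C–H and so persists), the enolate of 15 then C-acylates at the ketene carbon to give triketide 17, whose polyanion closes by attack of C2 on the lactone carbonyl C1, and the β-phosphoryl alkoxide 18 released by this closure undergoes Horner–Wittig syn-elimination of potassium diphenylphosphinate once KOt-Bu is added. The closest known reaction types are the crossed Claisen C-acylation of ester and ketone enolates by acid chlorides and ketenes, the Claisen cyclisation of 3,5,7-triketo esters to acylphloroglucinols and the Horner–Wittig olefination. The carbocycle closes in a 6-(enolendo)-exo-trig Dieckmann-type acylation, which at the same time opens the butanolide. The C6 stereocentre is set in the first acylation: the enolate geometry is fixed by the lactone ring, geranyl is already in place, the future prenyl group is the ring itself, and the bulky 2-(diphenylphosphoryl)propan-2-yl group on the S carbinol carbon should force the acyl group to enter trans to it (1,3-induction, as in the double alkylation of 5-substituted butanolides), which corresponds to R at C6. The step needs C- rather than O-acylation at both enolates and one acylation per electrophilic site; the order of addition (hindered lactone enolate first and added inversely, excess ketone enolate second) and the stability of the final triketonate anion as thermodynamic sink should secure this.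

**Compound list**

1 | diethyl malonate | CCOC(=O)CC(=O)OCC | starting material
2 | 1-bromo-3-methylbut-2-ene (prenyl bromide) | CC(C)=CCBr | starting material
3 | diethyl 2-(3-methylbut-2-en-1-yl)malonate | CCOC(=O)C(CC=C(C)C)C(=O)OCC | intermediate
4 | 2-(3-methylbut-2-en-1-yl)malonic acid | OC(=O)C(CC=C(C)C)C(=O)O | intermediate
5 | 2-(3-methylbut-2-en-1-yl)malonyl dichloride | ClC(=O)C(CC=C(C)C)C(Cl)=O | intermediate
6 | (chlorocarbonyl)(3-methylbut-2-en-1-yl)ketene [2-(3-methylbut-2-en-1-yl)-3-oxoprop-2-enoyl chloride] | CC(C)=CCC(=C=O)C(Cl)=O | intermediate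
7 | isopropyldiphenylphosphine | CC(C)P(c1ccccc1)c1ccccc1 | starting material
8 | isopropyldiphenylphosphine oxide | CC(C)P(=O)(c1ccccc1)c1ccccc1 | intermediate
9 | methyl 4-chloro-4-oxobutanoate | COC(=O)CCC(Cl)=O | starting material
10 | methyl 5-(diphenylphosphoryl)-5-methyl-4-oxohexanoate | COC(=O)CCC(=O)C(C)(C)P(=O)(c1ccccc1)c1ccccc1 | intermediate
11 | methyl (4S)-5-(diphenylphosphoryl)-4-hydroxy-5-methylhexanoate | COC(=O)CC[C@H](O)C(C)(C)P(=O)(c1ccccc1)c1ccccc1 | intermediate
12 | (5S)-5-[2-(diphenylphosphoryl)propan-2-yl]oxolan-2-one | O=C1CC[C@@H](C(C)(C)P(=O)(c2ccccc2)c2ccccc2)O1 | intermediate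
13 | geranyl bromide [(2E)-1-bromo-3,7-dimethylocta-2,6-diene] | CC(C)=CCC/C(C)=C/CBr | starting material
14 | (3R,5S)-3-[(2E)-3,7-dimethylocta-2,6-dien-1-yl]-5-[2-(diphenylphosphoryl)propan-2-yl]oxolan-2-one (geranyl trans to the 5-substituent) | O=C1[C@H](C/C=C(C)/CCC=C(C)C)C[C@@H](C(C)(C)P(=O)(c2ccccc2)c2ccccc2)O1 | intermediate
15 | acetophenone | CC(=O)c1ccccc1 | starting material
16 | (3S,5S)-3-[(2E)-3,7-dimethylocta-2,6-dien-1-yl]-5-[2-(diphenylphosphoryl)propan-2-yl]-3-[2-(3-methylbut-2-en-1-yl)-3-oxoprop-2-enoyl]oxolan-2-one (acylketene; acyl group trans to the 5-substituent) | O=C1[C@](C/C=C(C)/CCC=C(C)C)(C(=O)C(CC=C(C)C)=C=O)C[C@@H](C(C)(C)P(=O)(c2ccccc2)c2ccccc2)O1 | intermediate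
17 | (3S,5S)-3-[(2E)-3,7-dimethylocta-2,6-dien-1-yl]-5-[2-(diphenylphosphoryl)propan-2-yl]-3-[2-(3-methylbut-2-en-1-yl)-3,5-dioxo-5-phenylpentanoyl]oxolan-2-one (keto–enol mixture; the CH between the ketones is not a defined stereocentre) | O=C1[C@](C/C=C(C)/CCC=C(C)C)(C(=O)C(CC=C(C)C)C(=O)CC(=O)c2ccccc2)C[C@@H](C(C)(C)P(=O)(c3ccccc3)c3ccccc3)O1 | intermediate
18 | (6S)-6-[(2S)-3-(diphenylphosphoryl)-2-hydroxy-3-methylbutyl]-6-[(2E)-3,7-dimethylocta-2,6-dien-1-yl]-3-hydroxy-2-[hydroxy(phenyl)methylidene]-4-(3-methylbut-2-en-1-yl)cyclohex-3-ene-1,5-dione (kolanone with the C6 prenyl group replaced by the hydroxy phosphine oxide chain; same spatial arrangement at C6 as in 19; formed as its alkoxide) | CC(C)=CCC/C(C)=C/C[C@]1(C[C@H](O)C(C)(C)P(=O)(c2ccccc2)c2ccccc2)C(=O)C(CC=C(C)C)=C(O)/C(=C(\O)c2ccccc2)C1=O | intermediate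
19 | kolanone, (6R)-6-[(2E)-3,7-dimethylocta-2,6-dien-1-yl]-3-hydroxy-2-[hydroxy(phenyl)methylidene]-4,6-bis(3-methylbut-2-en-1-yl)cyclohex-3-ene-1,5-dione | CC(C)=CCC/C(C)=C/C[C@]1(CC=C(C)C)C(=O)C(CC=C(C)C)=C(O)/C(=C(\O)c2ccccc2)C1=O | target

**Step count.** Total: 8 steps. Longest linear sequence: 5 steps (steps 4 to 8, from 7 to 19).

**Steps most likely to fail**

Step 8. The telescoped sequence may lose material through O-acylation of either enolate, oligomerisation of the ketene electrophile, or sluggish Claisen closure onto the hindered lactone carbonyl. A chelation-driven reversal of the facial sense would be corrected by using the enantiomeric lactone from step 6. Fallback (sets out from 14, comes back at 17): the carbon–carbon bonds are made in separate flasks by established reactions. The lithium enolate of 14 is carboxylated with CO2, which should also enter trans to the 5-substituent, to give (3S,5S)-3-[(2E)-3,7-dimethylocta-2,6-dien-1-yl]-5-[2-(diphenylphosphoryl)propan-2-yl]-2-oxooxolane-3-carboxylic acid F1. Treatment with 1-chloro-N,N,2-trimethylprop-1-en-1-amine under neutral conditions converts it into the corresponding (3R,5S)-2-oxooxolane-3-carbonyl chloride F2. In parallel the dianion of purchased 1-phenylbutane-1,3-dione [2 LiN(i-Pr)2] is alkylated at its methyl terminus with 2 to give 7-methyl-1-phenyloct-6-ene-1,3-dione F3. The dianion of F3 is then acylated at its γ-carbon by F2 to give isolated 17, and KOt-Bu in N,N-dimethylformamide takes 17 through 18 to 19 as in step 8.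

Step 3. Hydrogen chloride released during chlorination and thermal dehydrochlorination may add to the trisubstituted alkene, and the ketene may oligomerise on distillation. Fallback (sets out from 4, comes back at 6): 4 is silylated with HN(SiMe3)2 to bis(trimethylsilyl) 2-(3-methylbut-2-en-1-yl)malonate F4. This reacts with (COCl)2 and catalytic N,N-dimethylformamide to give 5 with Me3SiCl in place of HCl. Dichloride 5 is then dehydrochlorinated at −78 °C in THF on polymer-bound 2-tert-butylimino-2-diethylamino-1,3-dimethylperhydro-1,3,2-diazaphosphorine, and the filtered, salt-free solution of 6 is used directly in step 8.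

Step 6. The Lewis-basic phosphoryl oxygen may bind the oxazaborolidine or the borane and erode facial discrimination at the hindered ketone. Fallback (sets out from 8, comes back at 12): the carbinol centre is made by carbon–carbon bond formation instead of reduction. Lithiated 8 is formylated with N,N-dimethylformamide to the non-enolisable 2-(diphenylphosphoryl)-2-methylpropanal F5. Brown allylation with the antipode of (Ipc)2B(allyl) that delivers the S alcohol gives (S)-2-(diphenylphosphoryl)-2-methylhex-5-en-3-ol F6. Hydroboration (9-BBN; NaBO3·4H2O) gives (S)-5-(diphenylphosphoryl)-5-methylhexane-1,4-diol F7, and 2,2,6,6-tetramethylpiperidin-1-oxyl (cat.) with PhI(OAc)2 oxidises the 1,4-diol to lactone 12.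

**Further compounds**

F1 | step 8 | (3S,5S)-3-[(2E)-3,7-dimethylocta-2,6-dien-1-yl]-5-[2-(diphenylphosphoryl)propan-2-yl]-2-oxooxolane-3-carboxylic acid | O=C1[C@](C/C=C(C)/CCC=C(C)C)(C(=O)O)C[C@@H](C(C)(C)P(=O)(c2ccccc2)c2ccccc2)O1
F2 | step 8 | (3R,5S)-3-[(2E)-3,7-dimethylocta-2,6-dien-1-yl]-5-[2-(diphenylphosphoryl)propan-2-yl]-2-oxooxolane-3-carbonyl chloride | O=C1[C@](C/C=C(C)/CCC=C(C)C)(C(Cl)=O)C[C@@H](C(C)(C)P(=O)(c2ccccc2)c2ccccc2)O1
F3 | step 8 | 7-methyl-1-phenyloct-6-ene-1,3-dione | O=C(CC(=O)CCC=C(C)C)c1ccccc1
F4 | step 3 | bis(trimethylsilyl) 2-(3-methylbut-2-en-1-yl)malonate | C[Si](C)(C)OC(=O)C(CC=C(C)C)C(=O)O[Si](C)(C)C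
F5 | step 6 | 2-(diphenylphosphoryl)-2-methylpropanal | CC(C)(C=O)P(=O)(c1ccccc1)c1ccccc1
F6 | step 6 | (S)-2-(diphenylphosphoryl)-2-methylhex-5-en-3-ol | C=CC[C@H](O)C(C)(C)P(=O)(c1ccccc1)c1ccccc1
F7 | step 6 | (S)-5-(diphenylphosphoryl)-5-methylhexane-1,4-diol | OCCC[C@H](O)C(C)(C)P(=O)(c1ccccc1)c1ccccc1
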